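The quinone ring (C1 and C4 carbonyls, C2 hydroxyl, C3 docosyl, C5 methoxyl, C6 H) is disconnected at C5–C6 and C2–C3. Its C2–C3–C4 triad is a 2-alkyl-1,3-dioxygenated unit flanked by oxygen-bearing C1 and C5, so the ring is a masked, mirror-symmetric 2-docosyl-4,6-dimethoxycyclohexane-1,3-dione. One base-mediated Michael–Dieckmann [3+3] annulation forms both bonds and the only ring from 1-methoxypentacosan-2-one, a ketone whose carbonyl sits between a CH2OMe group and a 23-carbon chain, and methyl 2-methoxyacrylate, placing all four ring oxygens. Dehydrogenation and oxidative loss of one methyl group, either one by symmetry, then deliver the hydroxyquinone.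

Key step: step 3

Assumption: the side chain is read as an unbranched docosyl group (22 carbons). The target has no stereocentre, and the sp3 centres of 4, 7 and 8 are transient, so these compounds are carried as racemates or diastereomer mixtures.

Design notes:
- Ketone 5 is assembled from a C22 halide and a C3 epoxide at 0 °C or above, so every intermediate stays in solution and no cryogenic organolithium or tin reagent is needed.
- Both ether groups and the ester leaving group are methyl or methoxide, so 8 is mirror-symmetric and alkoxide exchange cannot create isomers.
- Resorcinol 9 is very electron-rich; it is made without a chemical oxidant and oxidised at once.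

Step 1
Reactants: 1 1-bromodocosane; 2 2-(methoxymethyl)oxirane (racemic glycidyl methyl ether)
Product: 4 1-methoxypentacosan-2-ol (racemic), via docosylmagnesium bromide 3 (not isolated)
Conditions: Mg, THF, 50 °C; then CuI (10 mol %), 2, 0 °C → rt; 1 M HCl
Reagents that add atoms: none
Why: Copper-catalysed ring opening of a terminal epoxide by a primary Grignard reagent (SN2 at the unsubstituted oxirane carbon) should place the 22-carbon chain on the future C3 of the ketone; the carbinol centre is racemic and is erased in step 2.

Step 2
Reactants: 4 1-methoxypentacosan-2-ol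
Product: 5 1-methoxypentacosan-2-one
Conditions: Dess–Martin periodinane, CH2Cl2, rt
Reagents that add atoms: none
Why: Dess–Martin oxidation of the secondary alcohol should give the ketone under neutral, non-cryogenic conditions in which the waxy substrate stays dissolved and the ether is untouched; no stereocentre remains.

Step 3
Reactants: 5 1-methoxypentacosan-2-one; 6 methyl 2-methoxyprop-2-enoate (methyl 2-methoxyacrylate)
Product: 8 2-docosyl-4,6-dimethoxycyclohexane-1,3-dione (diastereomer mixture), via methyl 2,4-dimethoxy-5-oxooctacosanoate 7 (not isolated)
Conditions: KOtBu (2 equiv), THF, rt; 6 added slowly; then 45 °C; 1 M HCl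
Reagents that add atoms: none
Why: KOtBu equilibrates the enolates of 5, and the enolate carbon that carries the methoxy group, the more acidic site because of the inductive pull of oxygen, adds 1,4 to the unsubstituted β-carbon of 6 (C5–C6 of the quinone ring) to give keto ester 7. Proton transfer then places the enolate on the chain-bearing α-carbon, which attacks the ester carbonyl and expels methoxide (C2–C3), and deprotonation of the resulting 2-alkyl-1,3-dione by base makes the sequence irreversible until the acid quench. The closest known reaction type is the base-mediated Michael–Claisen [3+3] annulation of ketones with acrylates to cyclohexane-1,3-diones. The one ring, the six-membered carbocycle, closes in the Dieckmann stage by 6-exo-trig attack of the enolate carbon on the ester carbonyl. No stereocentre of the target is created; the sp3 centres of 8 form as an epimerisable mixture under no control and are flattened in step 4. The step needs site selectivity between the two α-carbons of 5 (the reverse pairing would give the 4-docosyl-2,6-dimethoxy isomer) and 1,4- over 1,2-addition; the acidifying methoxy group under equilibrating conditions secures the first, and the unhindered CH2 terminus of 6, added slowly to the preformed enolate, the second.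

Step 4
Reactants: 8 2-docosyl-4,6-dimethoxycyclohexane-1,3-dione
Product: 9 2-docosyl-4,6-dimethoxybenzene-1,3-diol
Conditions: Pd/C (10 wt % Pd on carbon), mesitylene, reflux (165 °C), argon sweep
Reagents that add atoms: none
Why: Heterogeneous palladium-catalysed dehydrogenation of a dihydroresorcinol to the resorcinol, driven by aromatisation and removal of H2 in the gas stream, should remove all sp3 ring centres, and the absence of acid or a chemical oxidant should spare both methoxy groups and the oxidation-prone product.

Step 5
Reactants: 9 2-docosyl-4,6-dimethoxybenzene-1,3-diol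
Product: 10 3-docosyl-2-hydroxy-5-methoxycyclohexa-2,5-diene-1,4-dione (target)
Conditions: (NH4)2Ce(NO3)6 (2.2 equiv), MeCN/THF/H2O, 0 °C
Reagents that add atoms: water, O
Why: Oxidative demethylation of a para-methoxyphenol by tetravalent cerium should give an aryloxy cation that water attacks at the methoxy-bearing carbon with loss of methanol, and because the arene is mirror-symmetric and hydroxyquinone tautomers interconvert, every mode of attack converges on 10.

Compound list
1 | 1-bromodocosane | CCCCCCCCCCCCCCCCCCCCCCBr | starting material
2 | 2-(methoxymethyl)oxirane (glycidyl methyl ether, racemic) | COCC1CO1 | starting material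
3 | docosylmagnesium bromide | CCCCCCCCCCCCCCCCCCCCCC[Mg]Br | intermediate (not isolated)
4 | 1-methoxypentacosan-2-ol (racemic) | CCCCCCCCCCCCCCCCCCCCCCCC(O)COC | intermediate
5 | 1-methoxypentacosan-2-one | CCCCCCCCCCCCCCCCCCCCCCCC(=O)COC | intermediate
6 | methyl 2-methoxyprop-2-enoate (methyl 2-methoxyacrylate) | C=C(OC)C(=O)OC | starting material
7 | methyl 2,4-dimethoxy-5-oxooctacosanoate (diastereomer mixture) | CCCCCCCCCCCCCCCCCCCCCCCC(=O)C(OC)CC(OC)C(=O)OC | intermediate (not isolated)
8 | 2-docosyl-4,6-dimethoxycyclohexane-1,3-dione (diastereomer mixture, mainly enolised) | CCCCCCCCCCCCCCCCCCCCCCC1C(=O)C(OC)CC(OC)C1=O | intermediate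
9 | 2-docosyl-4,6-dimethoxybenzene-1,3-diol | CCCCCCCCCCCCCCCCCCCCCCc1c(O)c(OC)cc(OC)c1O | intermediate
10 | 3-docosyl-2-hydroxy-5-methoxycyclohexa-2,5-diene-1,4-dione | CCCCCCCCCCCCCCCCCCCCCCC1=C(O)C(=O)C=C(OC)C1=O | target

Total step count: 5
Longest linear sequence: 5 steps (1 → 4 → 5 → 8 → 9 → 10)

Steps most likely to fail

1. Step 3.
   - Risk: the conjugate addition may start from the chain-side α-carbon, or the enolate may acylate at the ester first; either scrambles the ring substitution. The captodative acceptor may also react so slowly that aldol self-condensation of the ketone takes over.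
   - Fallback (sets out from 1, returns at 10): the ring is bought instead of built. Commercial 1,2,4,5-tetramethoxybenzene (COc1cc(OC)c(OC)cc1OC) is lithiated between two methoxy groups (n-BuLi, TMEDA, THF, 0 °C) and alkylated with 1 to give 3-docosyl-1,2,4,5-tetramethoxybenzene F1. (NH4)2Ce(NO3)6 in aqueous MeCN should oxidise this to 3-docosyl-2,5-dimethoxycyclohexa-2,5-diene-1,4-dione F2. HClO4 in dioxane should then hydrolyse the methoxy group beside the chain, whose conjugation is weakened by twisting, to give 10.

2. Step 4.
   - Risk: at 165 °C aromatisation may proceed by loss of methanol instead of hydrogen, and hydrogen held on the catalyst may reduce a carbonyl group of unreacted dione.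
   - Fallback (sets out from 8, returns at 9): an ionic dehydrogenation at 0 °C. TMSOTf and Et3N in CH2Cl2 should convert 8 into 3-docosyl-1,5-dimethoxy-2,4-bis(trimethylsilyloxy)cyclohexa-1,3-diene F3. After the ammonium salt is removed, DDQ (1 equiv) with 2,6-lutidine in CH2Cl2 should abstract hydride from the allylic, methoxy-bearing carbon, and proton loss gives [(2-docosyl-4,6-dimethoxy-1,3-phenylene)bis(oxy)]bis(trimethylsilane) F4. Methanolysis with citric acid in degassed MeOH returns 9.

3. Step 5.
   - Risk: one-electron oxidation of the free, very electron-rich bis-phenol may lead to radical coupling or ring nitration, and the acidic hydroxyquinone may degrade in the nitric acid medium.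
   - Fallback (sets out from 9, returns at 10): a two-electron, ionic oxidation. PhI(OAc)2 in MeOH at 0 °C should give the quinone monoketal 2-docosyl-3-hydroxy-4,4,6-trimethoxycyclohexa-2,5-dien-1-one F5, and dilute oxalic acid in THF/H2O should hydrolyse the ketal to 10.

Further compounds
F1 | step 3 | 3-docosyl-1,2,4,5-tetramethoxybenzene | CCCCCCCCCCCCCCCCCCCCCCc1c(OC)c(OC)cc(OC)c1OC
F2 | step 3 | 3-docosyl-2,5-dimethoxycyclohexa-2,5-diene-1,4-dione | CCCCCCCCCCCCCCCCCCCCCCC1=C(OC)C(=O)C=C(OC)C1=O
F3 | step 4 | 3-docosyl-1,5-dimethoxy-2,4-bis(trimethylsilyloxy)cyclohexa-1,3-diene | CCCCCCCCCCCCCCCCCCCCCCC1=C(O[Si](C)(C)C)C(OC)CC(OC)=C1O[Si](C)(C)C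
F4 | step 4 | [(2-docosyl-4,6-dimethoxy-1,3-phenylene)bis(oxy)]bis(trimethylsilane) | CCCCCCCCCCCCCCCCCCCCCCc1c(O[Si](C)(C)C)c(OC)cc(OC)c1O[Si](C)(C)C
F5 | step 5 | 2-docosyl-3-hydroxy-4,4,6-trimethoxycyclohexa-2,5-dien-1-one | CCCCCCCCCCCCCCCCCCCCCCC1=C(O)C(OC)(OC)C=C(OC)C1=O
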